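**Plan**

- Retrosynthesis: the C6 methoxy ketal and the methyl ester are adjusted last (ketal exchange, CH2OH to CO2Me). The ring is then cut at the peroxide O2–C3 bond, which reveals a ketal-bound hydroperoxide facing the C2–O bond of a (Z)-2-alkenyloxetane. Further cuts are the C6–OOH bond (H2O2 exchange on a dimethyl ketal), the oxetane O–CH2 bond, and the two C–C bonds flanking an alkyne.
- Enabling feature: the peroxy methine C3 carries ring oxygen O2, one hydrogen and a two-carbon arm, which is the substitution pattern of oxetane C2. C6 is a ketal carbon that can hold the hydroperoxide, and the ring C4=C5 bond, as a (Z)-alkene, keeps the two within reach.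
- Forward: heptadecanoic acid is turned into a propargylic dimethyl ketal alkyne, which is added to a three-carbon aldehyde. Asymmetric reduction, oxetane closure (first ring), semi-hydrogenation and perhydrolysis give the cyclisation substrate. The 1,2-dioxine (second ring) closes as the oxetane opens; oxidation, methylation and ketal equilibration finish the route.
- Stereochemistry: C3 comes from a Noyori transfer hydrogenation ((R)-carbinol), is retained in the Williamson closure and inverted in the peroxide alkylation to (S). C6 (R) is selected by acid equilibration of the ketal in methanol, separation and recycling of the epimer.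

Key step: step 12

Remark on the chemistry: 3-[(tert-butyldimethylsilyl)oxy]propanal is taken as a catalogue compound, and the facial sense of the transfer hydrogenation is assigned by analogy with simpler silyl ynones and would be confirmed on 13 by Mosher ester analysis.

**Route**

Step 1
Reactants: 1 heptadecanoic acid
Product: 3 N-methoxy-N-methylheptadecanamide, via N-heptadecanoylimidazole 2 (not isolated)
Conditions: CDI, CH2Cl2, rt; then MeNH(OMe)·HCl, rt
Reagents that add atoms: N,O-dimethylhydroxylamine hydrochloride, CNOC.Cl
Why: Weinreb amide formation through the acyl imidazolide is a standard amide coupling that needs no acid chloride and is well behaved for long-chain fatty acids.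

Step 2
Reactants: 3 N-methoxy-N-methylheptadecanamide; 4 ethynyltrimethylsilane
Product: 6 1-(trimethylsilyl)nonadec-1-yn-3-one, via lithium (trimethylsilyl)acetylide 5 (not isolated)
Conditions: 4, n-BuLi, THF, −78 °C; then 3, −78 → 0 °C; aq. NH4Cl
Reagents that add atoms: none
Why: Weinreb ketone synthesis with a lithium acetylide stops at the ynone because the chelated tetrahedral adduct survives until work-up, so over-addition should not occur.

Step 3
Reactants: 6 1-(trimethylsilyl)nonadec-1-yn-3-one
Product: 8 3,3-dimethoxynonadec-1-yne, via (3,3-dimethoxynonadec-1-yn-1-yl)trimethylsilane 7 (not isolated)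
Conditions: HC(OMe)3, MeOH, TsOH·H2O (cat.), rt; then K2CO3, rt
Reagents that add atoms: trimethyl orthoformate, COC(OC)OC; methanol, CO
Why: Acid-catalysed ketalisation with an orthoformate as water scavenger should convert the ynone into its dimethyl ketal while the silyl cap suppresses conjugate addition of methanol, and the base-mediated protodesilylation that follows in the same flask frees the terminal alkyne without touching the ketal.

Step 4
Reactants: 8 3,3-dimethoxynonadec-1-yne; 9 3-[(tert-butyldimethylsilyl)oxy]propanal
Product: 11 rac-1-[(tert-butyldimethylsilyl)oxy]-6,6-dimethoxydocos-4-yn-3-ol, via (3,3-dimethoxynonadec-1-yn-1-yl)lithium 10 (not isolated)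
Conditions: 8, n-BuLi, THF, −78 °C; then 9, −78 °C; aq. NH4Cl
Reagents that add atoms: none
Why: 1,2-Addition of a lithium acetylide to an aldehyde at low temperature outruns enolisation, and the base-stable ketal and silyl ether are spectators.

Step 5
Reactants: 11 rac-1-[(tert-butyldimethylsilyl)oxy]-6,6-dimethoxydocos-4-yn-3-ol
Product: 12 1-[(tert-butyldimethylsilyl)oxy]-6,6-dimethoxydocos-4-yn-3-one
Conditions: Dess–Martin periodinane, NaHCO3, CH2Cl2, 0 °C → rt
Reagents that add atoms: none
Why: Dess–Martin oxidation of a propargylic alcohol under bicarbonate buffer is mild enough to spare the ketal and to avoid β-elimination of the silyloxy group from the ynone.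

Step 6
Reactants: 12 1-[(tert-butyldimethylsilyl)oxy]-6,6-dimethoxydocos-4-yn-3-one
Product: 13 (3R)-1-[(tert-butyldimethylsilyl)oxy]-6,6-dimethoxydocos-4-yn-3-ol
Conditions: Ru[(R,R)-TsDPEN](p-cymene) (cat.), i-PrOH, rt
Reagents that add atoms: none
Why: Noyori asymmetric transfer hydrogenation differentiates the alkynyl from the alkyl flank of an ynone, and the (R,R)-ligand is expected to deliver hydride to the face that gives the (R)-propargylic alcohol, as with simpler 1-silyl ynones, while alkyne and ketal are inert to the catalyst.

Step 7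
Reactants: 13 (3R)-1-[(tert-butyldimethylsilyl)oxy]-6,6-dimethoxydocos-4-yn-3-ol
Product: 14 (3R)-6,6-dimethoxydocos-4-yne-1,3-diol
Conditions: Bu4NF, THF, 0 °C → rt; aq. NH4Cl
Reagents that add atoms: none
Why: Fluoride-mediated desilylation cleaves only the Si–O bond and leaves the ketal, the alkyne and the carbinol stereocentre untouched.

Step 8
Reactants: 14 (3R)-6,6-dimethoxydocos-4-yne-1,3-diol
Product: 15 (3R)-3-hydroxy-6,6-dimethoxydocos-4-yn-1-yl 4-methylbenzenesulfonate
Conditions: TsCl (1 equiv), pyridine, CH2Cl2, 0 °C
Reagents that add atoms: 4-methylbenzenesulfonyl chloride, Cc1ccc(cc1)S(=O)(=O)Cl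
Why: Selective sulfonylation with one equivalent of TsCl at low temperature should favour the unhindered primary hydroxyl over the secondary propargylic one, so the C–O bond at the stereocentre stays intact.

Step 9
Reactants: 15 (3R)-3-hydroxy-6,6-dimethoxydocos-4-yn-1-yl 4-methylbenzenesulfonate
Product: 16 (2R)-2-(3,3-dimethoxynonadec-1-yn-1-yl)oxetane
Conditions: NaH, THF, 0 °C → rt
Reagents that add atoms: none
Why: Intramolecular Williamson etherification (4-exo-tet) of a 1,3-diol monotosylate is the standard oxetane synthesis; the alkoxide oxygen is the nucleophile, so the carbinol configuration is retained as (R) at oxetane C2, and NaH instead of an alkoxide base avoids propargyl–allene isomerisation.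

Step 10
Reactants: 16 (2R)-2-(3,3-dimethoxynonadec-1-yn-1-yl)oxetane
Product: 17 (2R)-2-[(1Z)-3,3-dimethoxynonadec-1-en-1-yl]oxetane
Conditions: H2 (1 atm), Pd/CaCO3 poisoned with Pb(OAc)2 (Lindlar catalyst), quinoline, EtOAc, rt
Reagents that add atoms: none
Why: Lindlar semi-hydrogenation adds hydrogen syn and should stop at the (Z)-alkene, the geometry that later holds hydroperoxide and oxetane on the same side, while quinoline tempers the catalyst against hydrogenolysis of the allylic C–O bonds.

Step 11
Reactants: 17 (2R)-2-[(1Z)-3,3-dimethoxynonadec-1-en-1-yl]oxetane; 18 hydrogen peroxide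
Product: 19 (2R)-2-[(1Z)-3-hydroperoxy-3-methoxynonadec-1-en-1-yl]oxetane (both epimers at the hydroperoxy ketal carbon)
Conditions: anhydrous H2O2 in Et2O (excess), PPTS (cat.), 0 °C
Reagents that add atoms: none
Why: Acid-catalysed perhydrolysis of a ketal (trans-ketalisation with H2O2) is a known entry to α-methoxy hydroperoxides, and the allylic ketal should ionise under a pyridinium acid far more readily than the oxetane is activated, so one methoxy group is exchanged while the four-membered ring and the (Z)-alkene persist and the new ketal centre forms as both epimers, which is of no consequence here.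

Step 12
Reactants: 19 (2R)-2-[(1Z)-3-hydroperoxy-3-methoxynonadec-1-en-1-yl]oxetane (both ketal epimers)
Product: 20 2-[(3S)-6-hexadecyl-6-methoxy-3,6-dihydro-1,2-dioxin-3-yl]ethan-1-ol (both C6 epimers)
Conditions: Yb(OTf)3 (cat.), CH2Cl2, −20 → 0 °C
Reagents that add atoms: none
Why: Proposed new method: Yb(OTf)3 should bind the oxetane oxygen so that the terminal oxygen of the ketal-bound hydroperoxide displaces it from the allylic oxetane carbon by backside attack, an intramolecular SN2 alkylation of a peroxide driven by the strain of the four-membered ring, after which proton transfer leaves the former oxetane oxygen as the primary alcohol. The closest known reaction type is the Lewis-acid-promoted 5-exo and 6-exo opening of saturated oxetanes by tethered hydroperoxides, which runs with inversion; what is new is an allylic oxetane carbon as electrophile and a hydroperoxy ketal as nucleophile. The 1,2-dioxine closes in the 6-exo-tet mode, the breaking C–O bond lying outside the forming ring. The one new stereocentre, C3, is controlled by the substrate: inversion of the (R)-configured oxetane carbon should give (S), while the ketal carbon is a spectator and both of its epimers are carried forward. The step needs concerted displacement instead of ionisation to an allyl cation and attack at the methine instead of the oxetane CH2; the (Z)-alkene places the hydroperoxide over the methine carbon only (the other mode would be an eight-membered ring), and a weak oxophilic Lewis acid at low temperature in a non-nucleophilic solvent should favour the concerted path over cation formation and over ionisation of the ketal.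

Step 13
Reactants: 20 2-[(3S)-6-hexadecyl-6-methoxy-3,6-dihydro-1,2-dioxin-3-yl]ethan-1-ol (both C6 epimers)
Product: 22 2-[(3S)-6-hexadecyl-6-methoxy-3,6-dihydro-1,2-dioxin-3-yl]acetic acid (both C6 epimers), via 2-[(3S)-6-hexadecyl-6-methoxy-3,6-dihydro-1,2-dioxin-3-yl]acetaldehyde 21 (not isolated)
Conditions: TEMPO (cat.), PhI(OAc)2, MeCN/H2O, 0 °C → rt
Reagents that add atoms: water, O
Why: The TEMPO/PhI(OAc)2 oxidation in aqueous acetonitrile takes a primary alcohol through the aldehyde hydrate to the acid in one flask under weakly acidic, non-reducing conditions that should tolerate the peroxide and the alkene and give the base-sensitive β-peroxy aldehyde little time to eliminate.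

Step 14
Reactants: 22 2-[(3S)-6-hexadecyl-6-methoxy-3,6-dihydro-1,2-dioxin-3-yl]acetic acid (both C6 epimers)
Product: 23 methyl 2-[(3S)-6-hexadecyl-6-methoxy-3,6-dihydro-1,2-dioxin-3-yl]acetate (both C6 epimers)
Conditions: Me3SiCHN2, PhMe/MeOH, 0 °C
Reagents that add atoms: (trimethylsilyl)diazomethane, C[Si](C)(C)C=[N+]=[N-]
Why: Esterification with (trimethylsilyl)diazomethane in methanol is a neutral O-methylation of the carboxylic acid and avoids the base that would trigger β-elimination or Kornblum–DeLaMare cleavage of the dioxine.

Step 15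
Reactants: 23 methyl 2-[(3S)-6-hexadecyl-6-methoxy-3,6-dihydro-1,2-dioxin-3-yl]acetate (both C6 epimers)
Product: 24 methyl 2-[(3S,6R)-6-hexadecyl-6-methoxy-3,6-dihydro-1,2-dioxin-3-yl]acetate
Conditions: camphorsulfonic acid (cat.), MeOH, 0 °C → rt; chromatography; (6S) epimer returned to the same conditions
Reagents that add atoms: methanol, CO
Why: Acid-catalysed ketal exchange in methanol passes through the ring peroxycarbenium ion, so C6 equilibrates (and any hemiketal formed in step 13 is re-methylated) while C3 is not touched, and the (6R) epimer, with methoxy trans to the acetate arm, should be separable by chromatography from the (6S) epimer, which is recycled.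

**Compound list**

1 | heptadecanoic acid | CCCCCCCCCCCCCCCCC(=O)O | starting material
2 | N-heptadecanoylimidazole (not isolated) | CCCCCCCCCCCCCCCCC(=O)n1ccnc1 | intermediate
3 | N-methoxy-N-methylheptadecanamide | CCCCCCCCCCCCCCCCC(=O)N(C)OC | intermediate
4 | ethynyltrimethylsilane | C#C[Si](C)(C)C | starting material
5 | lithium (trimethylsilyl)acetylide (not isolated) | [Li]C#C[Si](C)(C)C | intermediate
6 | 1-(trimethylsilyl)nonadec-1-yn-3-one | CCCCCCCCCCCCCCCCC(=O)C#C[Si](C)(C)C | intermediate
7 | (3,3-dimethoxynonadec-1-yn-1-yl)trimethylsilane (not isolated) | CCCCCCCCCCCCCCCCC(OC)(OC)C#C[Si](C)(C)C | intermediate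
8 | 3,3-dimethoxynonadec-1-yne | CCCCCCCCCCCCCCCCC(OC)(OC)C#C | intermediate
9 | 3-[(tert-butyldimethylsilyl)oxy]propanal | O=CCCO[Si](C)(C)C(C)(C)C | starting material
10 | (3,3-dimethoxynonadec-1-yn-1-yl)lithium (not isolated) | CCCCCCCCCCCCCCCCC(OC)(OC)C#C[Li] | intermediate
11 | rac-1-[(tert-butyldimethylsilyl)oxy]-6,6-dimethoxydocos-4-yn-3-ol | CCCCCCCCCCCCCCCCC(OC)(OC)C#CC(O)CCO[Si](C)(C)C(C)(C)C | intermediate
12 | 1-[(tert-butyldimethylsilyl)oxy]-6,6-dimethoxydocos-4-yn-3-one | CCCCCCCCCCCCCCCCC(OC)(OC)C#CC(=O)CCO[Si](C)(C)C(C)(C)C | intermediate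
13 | (3R)-1-[(tert-butyldimethylsilyl)oxy]-6,6-dimethoxydocos-4-yn-3-ol | CCCCCCCCCCCCCCCCC(OC)(OC)C#C[C@H](O)CCO[Si](C)(C)C(C)(C)C | intermediate
14 | (3R)-6,6-dimethoxydocos-4-yne-1,3-diol | CCCCCCCCCCCCCCCCC(OC)(OC)C#C[C@H](O)CCO | intermediate
15 | (3R)-3-hydroxy-6,6-dimethoxydocos-4-yn-1-yl 4-methylbenzenesulfonate | CCCCCCCCCCCCCCCCC(OC)(OC)C#C[C@H](O)CCOS(=O)(=O)c1ccc(C)cc1 | intermediate
16 | (2R)-2-(3,3-dimethoxynonadec-1-yn-1-yl)oxetane | CCCCCCCCCCCCCCCCC(OC)(OC)C#C[C@@H]1OCC1 | intermediate
17 | (2R)-2-[(1Z)-3,3-dimethoxynonadec-1-en-1-yl]oxetane | CCCCCCCCCCCCCCCCC(OC)(OC)/C=C\[C@@H]1OCC1 | intermediate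
18 | hydrogen peroxide | OO | starting material
19 | (2R)-2-[(1Z)-3-hydroperoxy-3-methoxynonadec-1-en-1-yl]oxetane, both epimers at the hydroperoxy ketal carbon | CCCCCCCCCCCCCCCCC(OC)(OO)/C=C\[C@@H]1OCC1 | intermediate
20 | 2-[(3S)-6-hexadecyl-6-methoxy-3,6-dihydro-1,2-dioxin-3-yl]ethan-1-ol, both C6 epimers | CCCCCCCCCCCCCCCCC1(OC)C=C[C@H](CCO)OO1 | intermediate
21 | 2-[(3S)-6-hexadecyl-6-methoxy-3,6-dihydro-1,2-dioxin-3-yl]acetaldehyde (not isolated) | CCCCCCCCCCCCCCCCC1(OC)C=C[C@H](CC=O)OO1 | intermediate
22 | 2-[(3S)-6-hexadecyl-6-methoxy-3,6-dihydro-1,2-dioxin-3-yl]acetic acid, both C6 epimers | CCCCCCCCCCCCCCCCC1(OC)C=C[C@H](CC(=O)O)OO1 | intermediate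
23 | methyl 2-[(3S)-6-hexadecyl-6-methoxy-3,6-dihydro-1,2-dioxin-3-yl]acetate, both C6 epimers | CCCCCCCCCCCCCCCCC1(OC)C=C[C@H](CC(=O)OC)OO1 | intermediate
24 | methyl 2-[(3S,6R)-6-hexadecyl-6-methoxy-3,6-dihydro-1,2-dioxin-3-yl]acetate | CCCCCCCCCCCCCCCC[C@]1(OC)C=C[C@H](CC(=O)OC)OO1 | target

**Summary**

Total step count: 15. Longest linear sequence: 15 steps (1 to 24; compounds 4, 9 and 18 enter as purchased reagents).

**Steps most likely to fail**

1. Step 12. The Lewis acid may ionise the allylic oxetane C–O bond to an allyl cation, which would erode the configuration at C3 and let the alkene drift to (E). It may instead ionise the hydroperoxy ketal with loss of H2O2 before the ring closes. The fallback uses known reactions only, sets out from 8 and comes back at 24.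
   - Sonogashira coupling of 8 with methyl (2E)-3-iodoacrylate (PdCl2(PPh3)2, CuI, Et3N, THF) would give methyl (2E)-6,6-dimethoxydocos-2-en-4-ynoate F1.
   - Lindlar semi-hydrogenation would give methyl (2E,4Z)-6,6-dimethoxydocosa-2,4-dienoate F2.
   - Perhydrolysis as in step 11 would give methyl (2E,4Z)-6-hydroperoxy-6-methoxydocosa-2,4-dienoate F3.
   - Intramolecular peroxy-Michael addition (Et2NH, CF3CH2OH) is a 6-exo-trig closure that forms the same O2–C3 bond with the ester arm already in place. It would give methyl 2-(6-hexadecyl-6-methoxy-3,6-dihydro-1,2-dioxin-3-yl)acetate F4 as all four stereoisomers.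
   - Equilibration of F4 in acidic methanol, chromatographic separation of the racemate with methoxy trans to the arm, and resolution by HPLC on a chiral stationary phase would deliver 24.
   - The price is that C3 is no longer set by a reagent-controlled step.

2. Step 11. The exchange may run on to the geminal dihydroperoxide, the alkene may isomerise through the methoxyallyl cation, or the acid may open the oxetane prematurely with methanol or H2O2. The fallback sets out from 17 and comes back at 20.
   - The perhydrolysis is pushed deliberately to completion (excess H2O2, Re2O7 (cat.), MeCN) to give (2R)-2-[(1Z)-3,3-dihydroperoxynonadec-1-en-1-yl]oxetane F5. Either hydroperoxide of F5 can close the ring and no ketal epimers exist.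
   - Cyclisation with Yb(OTf)3 as in step 12 would give 2-[(3S)-6-hexadecyl-6-hydroperoxy-3,6-dihydro-1,2-dioxin-3-yl]ethan-1-ol F6.
   - Camphorsulfonic acid in methanol would then exchange the exocyclic hydroperoxide for methoxy through the ring peroxycarbenium ion to give 20.

3. Step 15. The thermodynamic distribution of the C6 epimers may be unfavourable for the (6R) isomer, and repeated exposure to acid may slowly degrade the peroxyketal. The fallback sets out from 23 and comes back at 24.
   - The mixed ketal is hydrolysed (PPTS, acetone/H2O) to the hemiketal methyl 2-[(3S)-6-hexadecyl-6-hydroxy-3,6-dihydro-1,2-dioxin-3-yl]acetate F7, whose C6 epimers interconvert by ring–chain tautomerism.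
   - F7 is methylated irreversibly without acid (MeOTf, 2,6-di-tert-butyl-4-methylpyridine, CH2Cl2, 0 °C). The epimer distribution is then set by the relative rates of O-alkylation (Curtin–Hammett situation) instead of by ketal stability.
   - Chromatography as before would give 24.

**Further compounds**

F1 | step 12 | methyl (2E)-6,6-dimethoxydocos-2-en-4-ynoate | CCCCCCCCCCCCCCCCC(OC)(OC)C#C/C=C/C(=O)OC
F2 | step 12 | methyl (2E,4Z)-6,6-dimethoxydocosa-2,4-dienoate | CCCCCCCCCCCCCCCCC(OC)(OC)/C=C\C=C\C(=O)OC
F3 | step 12 | methyl (2E,4Z)-6-hydroperoxy-6-methoxydocosa-2,4-dienoate | CCCCCCCCCCCCCCCCC(OC)(OO)/C=C\C=C\C(=O)OC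
F4 | step 12 | methyl 2-(6-hexadecyl-6-methoxy-3,6-dihydro-1,2-dioxin-3-yl)acetate, all four stereoisomers | CCCCCCCCCCCCCCCCC1(OC)C=CC(CC(=O)OC)OO1
F5 | step 11 | (2R)-2-[(1Z)-3,3-dihydroperoxynonadec-1-en-1-yl]oxetane | CCCCCCCCCCCCCCCCC(OO)(OO)/C=C\[C@@H]1OCC1
F6 | step 11 | 2-[(3S)-6-hexadecyl-6-hydroperoxy-3,6-dihydro-1,2-dioxin-3-yl]ethan-1-ol, both C6 epimers | CCCCCCCCCCCCCCCCC1(OO)C=C[C@H](CCO)OO1
F7 | step 15 | methyl 2-[(3S)-6-hexadecyl-6-hydroxy-3,6-dihydro-1,2-dioxin-3-yl]acetate, both C6 epimers | CCCCCCCCCCCCCCCCC1(O)C=C[C@H](CC(=O)OC)OO1
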